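The route rests on cutting C1–C2 and C3–C4 of the five-carbon linker (C1 carbinol to C5) between the epoxycyclohexene ring B and the methylidenecyclohexane ring A. The feature used is the (2Z)-C2=C3 alkene with CH3 on C3, lying between carbinol C1 on the quaternary epoxide carbon of ring B and the (4E)-C4=C5 alkene on ring A: formally propyne to which a carbonyl carbon (at C2) and an alkenyl carbon (at C3) were added syn. One nickel-catalysed three-component coupling of a persilylated ring-B epoxy aldehyde, propyne and the alkenylzirconocene of a ring-A terminal alkyne makes both bonds, the Z alkene and C1; buffered fluoride then frees the pentol.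

Key step: step 16

Remark: ring B is numbered as a 7-oxabicyclo[4.1.0]hept-3-ene with C1 the quaternary epoxide carbon; the coupling partners and coupled product were checked against the target and needed no structural correction (only CIP letters change with priorities); the one design change is a TES instead of a TBS ether on the hindered ring-A oxygen, so that the last step can run under buffered fluoride.

Step 1
Reactants: 1 geranyl acetate
Product: 2 (6R)-6,7-epoxygeranyl acetate
Conditions: D-fructose-derived Shi ketone (30 mol%), Oxone, K2CO3, Bu4NHSO4, MeCN/DMM–aq. borate buffer (pH 10.5), 0 °C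
Reagents that add atoms: Oxone (potassium peroxymonosulfate), [K+].[O-]S(=O)(=O)OO
Why: Shi asymmetric epoxidation: the chiral dioxirane should select the electron-rich 6,7-alkene over the acetate-deactivated 2,3-alkene and, through the spiro transition state, deliver oxygen to the face that makes C6 R.

Step 2
Reactants: 2 (6R)-6,7-epoxygeranyl acetate
Product: 3 cis-hydroxy acetate of ring A
Conditions: Cp2TiCl2 (2.2 equiv), Mn dust, THF, rt; then 1 M HCl
Reagents that add atoms: none
Why: Titanocene(III)-mediated reductive epoxide opening and 6-endo radical cyclisation (Nugent–RajanBabu chemistry): the tertiary radical adds to the 2,3-alkene through a chair with the O–Ti and CH2OAc groups equatorial, so C1 is set cis to the retained carbinol C3 (1S,3R), and Ti(III) capture with β-hydride loss from the new tertiary radical should give the exocyclic methylene.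

Step 3
Reactants: 3 cis-hydroxy acetate of ring A
Product: 4 TES ether acetate
Conditions: TESCl, imidazole, DMAP (cat.), DMF, rt
Reagents that add atoms: chlorotriethylsilane, CC[Si](Cl)(CC)CC
Why: Standard silyl ether formation; TES is chosen for this neopentyl-type oxygen because a TBS ether here would need forcing fluoride at the end.

Step 4
Reactants: 4 TES ether acetate
Product: 5 primary alcohol
Conditions: K2CO3 (cat.), MeOH, 0 °C to rt
Reagents that add atoms: none
Why: Base-catalysed methanolysis (transesterification) of the primary acetate; the hindered TES ether and the alkene are inert.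

Step 5
Reactants: 5 primary alcohol
Product: 6 β,γ-unsaturated aldehyde
Conditions: Dess–Martin periodinane, NaHCO3, CH2Cl2, 0 °C
Reagents that add atoms: none
Why: Dess–Martin oxidation under buffered, non-basic conditions should give the aldehyde without epimerisation at C1 or migration of the exocyclic alkene; it is used at once.

Step 6
Reactants: 6 β,γ-unsaturated aldehyde
Product: 7 1,1-dibromoalkene
Conditions: CBr4, PPh3, Zn, CH2Cl2, rt (ylide preformed); then 6, 0 °C to rt
Reagents that add atoms: carbon tetrabromide, BrC(Br)(Br)Br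
Why: Ramirez dibromoolefination (first stage of the Corey–Fuchs sequence) is a neutral Wittig-type reaction that should leave the α-stereocentre and the exocyclic alkene alone.

Step 7
Reactants: 7 1,1-dibromoalkene
Product: 8 ring-A alkyne (TES ether)
Conditions: n-BuLi (2.2 equiv), THF, −78 to −20 °C; aq. NH4Cl
Reagents that add atoms: none
Why: Second stage of the Corey–Fuchs sequence: Br/Li exchange, α-elimination and Fritsch–Buttenberg–Wiechell 1,2-shift give the lithium acetylide, protonated on work-up; the ring stereocentres are untouched.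

Step 8
Reactants: 9 dimethyl succinylsuccinate
Product: 10 (1S,2S,4S,5S)-diol diester
Conditions: H2 (80 atm), RuCl2[(S)-BINAP](dmf)n (1 mol%), MeOH/CH2Cl2, 50 °C
Reagents that add atoms: none
Why: Noyori asymmetric hydrogenation of a cyclic bis(β-keto ester): the (S)-BINAP–Ru catalyst should set both carbinol centres S (the second reduction sharpening the ee), while the ester-bearing centres equilibrate and end trans to OH (dynamic kinetic resolution) and are erased later.

Step 9
Reactants: 10 (1S,2S,4S,5S)-diol diester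
Product: 11 bis-TBS ether diester
Conditions: TBSCl, imidazole, DMF, rt
Reagents that add atoms: tert-butyldimethylsilyl chloride, CC(C)(C)[Si](C)(C)Cl
Why: Standard silylation of the two secondary β-hydroxy ester alcohols under non-eliminating conditions.

Step 10
Reactants: 11 bis-TBS ether diester
Product: 13 bis(phenylselanyl) diester, via bis(ketene silyl acetal) 12 (not isolated)
Conditions: LDA (2.5 equiv), TMSCl (6 equiv, premixed), THF, −78 °C to rt; evaporate; PhSeCl (2.3 equiv), CH2Cl2, −78 °C
Reagents that add atoms: benzeneselenenyl chloride, Cl[Se]c1ccccc1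
Why: In-situ-quench enolisation traps each ester enolate as its ketene silyl acetal before silanolate can be expelled from the β-carbon, and electrophilic selenenylation of the ketene acetals then places PhSe on both α-carbons (the configuration there is of no consequence).

Step 11
Reactants: 13 bis(phenylselanyl) diester
Product: 15 cyclohexadiene diester bis-TBS ether, via bis-selenoxide 14 (not isolated)
Conditions: 30% H2O2, pyridine, CH2Cl2, 0 °C to rt
Reagents that add atoms: none
Why: Selenoxide syn-elimination: each selenoxide should eliminate toward the ring CH2 and not toward the silyloxy-bearing carbon (elimination away from oxygen), giving both enoate double bonds with the carbinol centres intact.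

Step 12
Reactants: 15 cyclohexadiene diester bis-TBS ether
Product: 16 C2-symmetric bis(allylic alcohol)
Conditions: DIBAL-H (4.5 equiv), CH2Cl2, −78 °C; Rochelle salt
Reagents that add atoms: none
Why: DIBAL-H 1,2-reduction of both enoates to the allylic alcohols at low temperature, with the silyl ethers and the diene untouched.

Step 13
Reactants: 16 C2-symmetric bis(allylic alcohol)
Product: 17 mono-TBS ether
Conditions: TBSCl (1.0 equiv), imidazole, CH2Cl2, −20 °C; recovered 16 recycled
Reagents that add atoms: tert-butyldimethylsilyl chloride, CC(C)(C)[Si](C)(C)Cl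
Why: Monosilylation of a C2-symmetric diol: the two hydroxymethyl groups are homotopic, so a single mono-ether should form, and imidazole replaces a strong base to avoid 1,3-silyl migration.

Step 14
Reactants: 17 mono-TBS ether
Product: 18 epoxy alcohol
Conditions: Ti(OiPr)4 (20 mol%), L-(+)-DET (24 mol%), TBHP, 4 Å MS, CH2Cl2, −20 °C
Reagents that add atoms: tert-butyl hydroperoxide, CC(C)(C)OO
Why: Katsuki–Sharpless asymmetric epoxidation: only the alkene carrying the free hydroxymethyl group is activated, and L-(+)-tartrate delivers oxygen to the face anti to both flanking silyloxy groups (matched case), which sets C1 and C6 of the oxabicycle.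

Step 15
Reactants: 18 epoxy alcohol
Product: 19 ring-B epoxy aldehyde (tris-TBS)
Conditions: Dess–Martin periodinane, NaHCO3, CH2Cl2, 0 °C to rt
Reagents that add atoms: none
Why: Dess–Martin oxidation of the primary epoxy alcohol; the α,β-epoxy aldehyde has a quaternary α-carbon and cannot enolise.

Step 16
Reactants: 19 ring-B epoxy aldehyde (tris-TBS); 20 propyne; 8 ring-A alkyne (TES ether)
Product: 22 coupled (2Z,4E)-dienyl carbinol tetrasilyl ether, via alkenylzirconocene chloride 21 (not isolated)
Conditions: 8 (1.6 equiv), Cp2Zr(H)Cl (1.5 equiv), THF, rt; this solution and propyne (3 equiv) added slowly to 19, ZnCl2 (1.0 equiv), Ni(cod)2 (15 mol%), THF, 0 °C; aq. NH4Cl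
Reagents that add atoms: none
Why: Proposed new method: Ni(0) should bind propyne and the Zn(II)-activated aldehyde and cyclise oxidatively to an oxanickelacyclopentene with the new C1–C2 bond on the unsubstituted alkyne carbon and nickel on the methyl-bearing C3; alkenyl transfer from 21 (zirconium to nickel, shuttled by zinc) and reductive elimination then form C3–C4 with retention, so C1 and C4 end cis (2Z) and the hydrozirconation-derived alkene stays E. The closest known reaction types are nickel-catalysed alkylative couplings of aldehydes, alkynes and organozincs, and nickel-catalysed ynal cyclisations terminated by alkenylzirconocenes. No ring is closed. The one new stereocentre, C1 (S), is to be set by the substrate: Zn(II) bridging the carbonyl and epoxide oxygens holds C=O syn to the epoxide C–O bond, and the alkyne carbon then approaches past the epoxide CH (C6) and not past the silyloxy-bearing C2. The step needs alkyne regioselectivity (H against CH3 at propyne with no bulky ligand on nickel), syn addition (inherent in the metallacycle) and reaction at the aldehyde in preference to the epoxide (a non-enolisable, α-oxygenated aldehyde that should cyclise fast, next to an epoxide with no allylic activation).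

Step 17
Reactants: 22 coupled (2Z,4E)-dienyl carbinol tetrasilyl ether
Product: 23 target pentol
Conditions: TBAF, AcOH (1:1, 8 equiv), THF, 0 °C to rt
Reagents that add atoms: none
Why: Fluoride-driven Si–O cleavage of the TES and three TBS ethers; acetic acid buffering keeps the alkoxides protonated so that no Payne-type epoxide migration toward the C1, C2 or C5 oxygens should occur, and no stereocentre is touched.

Compound list
1 | geranyl acetate, (2E)-3,7-dimethylocta-2,6-dien-1-yl acetate | CC(=O)OC/C=C(\C)CCC=C(C)C | starting material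
2 | (2E)-5-[(2R)-3,3-dimethyloxiran-2-yl]-3-methylpent-2-en-1-yl acetate | CC(=O)OC/C=C(\C)CC[C@H]1OC1(C)C | intermediate
3 | [(1S,3R)-3-hydroxy-2,2-dimethyl-6-methylidenecyclohexyl]methyl acetate (OH and CH2OAc cis) | C=C1CC[C@@H](O)C(C)(C)[C@H]1COC(C)=O | intermediate
4 | [(1S,3R)-2,2-dimethyl-6-methylidene-3-(triethylsilyloxy)cyclohexyl]methyl acetate | C=C1CC[C@@H](O[Si](CC)(CC)CC)C(C)(C)[C@H]1COC(C)=O | intermediate
5 | [(1S,3R)-2,2-dimethyl-6-methylidene-3-(triethylsilyloxy)cyclohexyl]methanol | C=C1CC[C@@H](O[Si](CC)(CC)CC)C(C)(C)[C@H]1CO | intermediate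
6 | (1S,3R)-2,2-dimethyl-6-methylidene-3-(triethylsilyloxy)cyclohexane-1-carbaldehyde | C=C1CC[C@@H](O[Si](CC)(CC)CC)C(C)(C)[C@H]1C=O | intermediate
7 | {[(1R,3S)-3-(2,2-dibromoethenyl)-2,2-dimethyl-4-methylidenecyclohexyl]oxy}triethylsilane | C=C1CC[C@@H](O[Si](CC)(CC)CC)C(C)(C)[C@H]1C=C(Br)Br | intermediate
8 | triethyl{[(1R,3R)-3-ethynyl-2,2-dimethyl-4-methylidenecyclohexyl]oxy}silane | C=C1CC[C@@H](O[Si](CC)(CC)CC)C(C)(C)[C@H]1C#C | intermediate
9 | dimethyl succinylsuccinate (dimethyl 2,5-dioxocyclohexane-1,4-dicarboxylate) | COC(=O)C1CC(=O)C(C(=O)OC)CC1=O | starting material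
10 | dimethyl (1S,2S,4S,5S)-2,5-dihydroxycyclohexane-1,4-dicarboxylate | COC(=O)[C@H]1C[C@H](O)[C@@H](C(=O)OC)C[C@@H]1O | intermediate
11 | dimethyl (1S,2S,4S,5S)-2,5-bis[(tert-butyldimethylsilyl)oxy]cyclohexane-1,4-dicarboxylate | COC(=O)[C@H]1C[C@H](O[Si](C)(C)C(C)(C)C)[C@@H](C(=O)OC)C[C@@H]1O[Si](C)(C)C(C)(C)C | intermediate
12 | bis(ketene methyl trimethylsilyl acetal) of 11 (enol ether geometry undefined) | COC(O[Si](C)(C)C)=C1C[C@H](O[Si](C)(C)C(C)(C)C)C(=C(OC)O[Si](C)(C)C)C[C@@H]1O[Si](C)(C)C(C)(C)C | intermediate (not isolated)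
13 | dimethyl (2S,5S)-2,5-bis[(tert-butyldimethylsilyl)oxy]-1,4-bis(phenylselanyl)cyclohexane-1,4-dicarboxylate (C1/C4 epimers, not controlled) | COC(=O)C1([Se]c2ccccc2)C[C@H](O[Si](C)(C)C(C)(C)C)C(C(=O)OC)([Se]c2ccccc2)C[C@@H]1O[Si](C)(C)C(C)(C)C | intermediate
14 | bis-selenoxide of 13 | COC(=O)C1([Se](=O)c2ccccc2)C[C@H](O[Si](C)(C)C(C)(C)C)C(C(=O)OC)([Se](=O)c2ccccc2)C[C@@H]1O[Si](C)(C)C(C)(C)C | intermediate (not isolated)
15 | dimethyl (3S,6S)-3,6-bis[(tert-butyldimethylsilyl)oxy]cyclohexa-1,4-diene-1,4-dicarboxylate | COC(=O)C1=C[C@H](O[Si](C)(C)C(C)(C)C)C(C(=O)OC)=C[C@@H]1O[Si](C)(C)C(C)(C)C | intermediate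
16 | [(3S,6S)-3,6-bis[(tert-butyldimethylsilyl)oxy]cyclohexa-1,4-diene-1,4-diyl]dimethanol | OCC1=C[C@H](O[Si](C)(C)C(C)(C)C)C(CO)=C[C@@H]1O[Si](C)(C)C(C)(C)C | intermediate
17 | {(3S,6S)-3,6-bis[(tert-butyldimethylsilyl)oxy]-4-{[(tert-butyldimethylsilyl)oxy]methyl}cyclohexa-1,4-dien-1-yl}methanol | OCC1=C[C@H](O[Si](C)(C)C(C)(C)C)C(CO[Si](C)(C)C(C)(C)C)=C[C@@H]1O[Si](C)(C)C(C)(C)C | intermediate
18 | [(1S,2S,5R,6S)-2,5-bis[(tert-butyldimethylsilyl)oxy]-4-{[(tert-butyldimethylsilyl)oxy]methyl}-7-oxabicyclo[4.1.0]hept-3-en-1-yl]methanol (epoxide anti to both ring silyloxy groups) | OC[C@]12O[C@H]1[C@H](O[Si](C)(C)C(C)(C)C)C(CO[Si](C)(C)C(C)(C)C)=C[C@@H]2O[Si](C)(C)C(C)(C)C | intermediate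
19 | (1S,2S,5R,6S)-2,5-bis[(tert-butyldimethylsilyl)oxy]-4-{[(tert-butyldimethylsilyl)oxy]methyl}-7-oxabicyclo[4.1.0]hept-3-ene-1-carbaldehyde | O=C[C@]12O[C@H]1[C@H](O[Si](C)(C)C(C)(C)C)C(CO[Si](C)(C)C(C)(C)C)=C[C@@H]2O[Si](C)(C)C(C)(C)C | intermediate
20 | propyne | CC#C | starting material
21 | chlorobis(cyclopentadienyl){(E)-2-[(1S,3R)-2,2-dimethyl-6-methylidene-3-(triethylsilyloxy)cyclohexyl]ethenyl}zirconium (Cp rings drawn σ-bonded) | C=C1CC[C@@H](O[Si](CC)(CC)CC)C(C)(C)[C@H]1/C=C/[Zr](Cl)(C2C=CC=C2)C2C=CC=C2 | intermediate (not isolated)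
22 | (1S,2Z,4E)-1-[(1S,2S,5R,6S)-2,5-bis[(tert-butyldimethylsilyl)oxy]-4-{[(tert-butyldimethylsilyl)oxy]methyl}-7-oxabicyclo[4.1.0]hept-3-en-1-yl]-5-[(1S,3R)-2,2-dimethyl-6-methylidene-3-(triethylsilyloxy)cyclohexyl]-3-methylpenta-2,4-dien-1-ol | C=C1CC[C@@H](O[Si](CC)(CC)CC)C(C)(C)[C@H]1/C=C/C(C)=C\[C@H](O)[C@]12O[C@H]1[C@H](O[Si](C)(C)C(C)(C)C)C(CO[Si](C)(C)C(C)(C)C)=C[C@@H]2O[Si](C)(C)C(C)(C)C | intermediate
23 | (1R,2S,5R,6S)-1-{(1S,2Z,4E)-1-hydroxy-5-[(1S,3R)-3-hydroxy-2,2-dimethyl-6-methylidenecyclohexyl]-3-methylpenta-2,4-dien-1-yl}-4-(hydroxymethyl)-7-oxabicyclo[4.1.0]hept-3-ene-2,5-diol | C=C1CC[C@@H](O)C(C)(C)[C@H]1/C=C/C(C)=C\[C@H](O)[C@]12O[C@H]1[C@H](O)C(CO)=C[C@@H]2O | target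

Total step count: 17. Longest linear sequence: 10 steps (steps 8–17, from dimethyl succinylsuccinate); the ring-A branch contributes 7 steps before the coupling.

Steps most likely to fail

Step 16 (proposed new method). The alkenyl group may be transferred straight to the carbonyl without uptake of propyne, propyne may oligomerise on nickel(0), nickel(0) may open the epoxide next to the carbonyl, or the two carbonyl faces may be poorly differentiated. The fallback uses known chemistry, sets out from 19 (with 8 for the last operation) and returns at 22. Addition of 1-propynylmagnesium bromide to 19 (THF, −78 °C) gives the C1-epimeric propargylic alcohols F1. Dess–Martin oxidation gives the ynone F2. Noyori transfer hydrogenation with RuCl[(R,R)-TsDPEN](p-cymene) in 2-propanol reduces it under catalyst control to the (1S)-propargylic alcohol F3. Hydroxyl-directed trans-hydroalumination with Red-Al followed by iodine gives the (Z)-3-iodo allylic alcohol F4, iodine cis to C1; the tertiary epoxide carbon should resist hydride delivery. Negishi coupling of F4 with the alkenylzirconocene 21 (Pd(PPh3)4, ZnCl2, THF, rt, excess 21) then gives 22 with retention at both alkenes.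

Step 10. Expulsion of silanolate from the β-carbon of the ester enolates, or incomplete twofold enolisation, may outrun silyl trapping. The fallback sets out from 10 and returns at 15. The unprotected diol diester is converted into its fourfold lithiated alkoxide–enolate (Fráter–Seebach conditions: LDA 4.5 equiv, THF/DMPU, −50 to −20 °C), in which β-elimination is blocked, and selenenylated with PhSeBr to the bis(phenylselanyl) diol F5. Hydrogen peroxide with pyridine gives the bis-selenoxide F6, which eliminates away from the carbinol carbons to the diene diol diester F7. Silylation of F7 (TBSCl, imidazole, DMF) gives 15.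

Step 6. During a slow olefination at the hindered aldehyde the exocyclic double bond may move into conjugation with the carbonyl, or C1 may epimerise. The fallback sets out from 6 and returns at 8. Colvin homologation with lithiated trimethylsilyldiazomethane (TMSCHN2, n-BuLi, THF, −78 to 0 °C) adds to the carbonyl at low temperature, and the alkylidene carbene formed rearranges by 1,2-hydrogen shift directly to the alkyne. This skips 7 and makes no new compound (F0).

Further compounds
F1 | step 16 | 1-[(1S,2S,5R,6S)-2,5-bis[(tert-butyldimethylsilyl)oxy]-4-{[(tert-butyldimethylsilyl)oxy]methyl}-7-oxabicyclo[4.1.0]hept-3-en-1-yl]but-2-yn-1-ol (C1 epimers) | CC#CC(O)[C@]12O[C@H]1[C@H](O[Si](C)(C)C(C)(C)C)C(CO[Si](C)(C)C(C)(C)C)=C[C@@H]2O[Si](C)(C)C(C)(C)C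
F2 | step 16 | 1-[(1S,2S,5R,6S)-2,5-bis[(tert-butyldimethylsilyl)oxy]-4-{[(tert-butyldimethylsilyl)oxy]methyl}-7-oxabicyclo[4.1.0]hept-3-en-1-yl]but-2-yn-1-one | CC#CC(=O)[C@]12O[C@H]1[C@H](O[Si](C)(C)C(C)(C)C)C(CO[Si](C)(C)C(C)(C)C)=C[C@@H]2O[Si](C)(C)C(C)(C)C
F3 | step 16 | (1S)-1-[(1S,2S,5R,6S)-2,5-bis[(tert-butyldimethylsilyl)oxy]-4-{[(tert-butyldimethylsilyl)oxy]methyl}-7-oxabicyclo[4.1.0]hept-3-en-1-yl]but-2-yn-1-ol | CC#C[C@H](O)[C@]12O[C@H]1[C@H](O[Si](C)(C)C(C)(C)C)C(CO[Si](C)(C)C(C)(C)C)=C[C@@H]2O[Si](C)(C)C(C)(C)C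
F4 | step 16 | (1S,2Z)-1-[(1S,2S,5R,6S)-2,5-bis[(tert-butyldimethylsilyl)oxy]-4-{[(tert-butyldimethylsilyl)oxy]methyl}-7-oxabicyclo[4.1.0]hept-3-en-1-yl]-3-iodobut-2-en-1-ol | C/C(I)=C/[C@H](O)[C@]12O[C@H]1[C@H](O[Si](C)(C)C(C)(C)C)C(CO[Si](C)(C)C(C)(C)C)=C[C@@H]2O[Si](C)(C)C(C)(C)C
F5 | step 10 | dimethyl (2S,5S)-2,5-dihydroxy-1,4-bis(phenylselanyl)cyclohexane-1,4-dicarboxylate (C1/C4 epimers) | COC(=O)C1([Se]c2ccccc2)C[C@H](O)C(C(=O)OC)([Se]c2ccccc2)C[C@@H]1O
F6 | step 10 | bis-selenoxide of F5 | COC(=O)C1([Se](=O)c2ccccc2)C[C@H](O)C(C(=O)OC)([Se](=O)c2ccccc2)C[C@@H]1O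
F7 | step 10 | dimethyl (3S,6S)-3,6-dihydroxycyclohexa-1,4-diene-1,4-dicarboxylate | COC(=O)C1=C[C@H](O)C(C(=O)OC)=C[C@@H]1O
F0 | step 6 | none | none
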